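**Plan**

1. Retrosynthetic cuts, in order: the aryl O–CH3 (protecting group); the C2′–C3′ bond; in the chroman half O1–C8a, C4–C4a and the prenyl C=C of (R)-linalool; in the side-chain half the bonds around a propyne unit, back to (R)-citronellyl bromide.
2. Enabling feature: C2′–C3′ is an unsubstituted CH2–CH2 link. Once cut, both ends are primary carbons, so each half can be a carboxylic acid (a chroman-2-ylpropanoic acid and a C15 3-methyl acid) whose CO2 is the traceless activating group.
3. C2 and C4′ are never radical sites and the C11′=C12′ alkene is eight bonds from C3′. The easily oxidised 6-oxygenated benzopyran ring rules out anodic Kolbe coupling, so both primary radicals are made reductively from N-acyloxyphthalimides at nickel in one electrolysis.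
4. Forward: the dihydropyran ring is built first (C4–C4a by Suzuki coupling, then O1–C8a by Pd-catalysed C–O coupling), the prenyl end is cleaved to CO2H, the two esters are joined electrochemically, and the methyl ether is removed last.
5. Stereochemistry: C2 from (R)-linalool (its C–O bond is never broken), C8′ from (R)-citronellyl bromide, C4′ from Ru–(S)-BINAP hydrogenation of an (E)-allylic alcohol.

Key step: step 12

Assumption: (R)-(−)-linalool and (R)-(−)-citronellyl bromide are used in enantiomerically pure commercial grade; side-chain carbons carry primes (C1′ is the CH2 on C2 of the chroman).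

**Route**

Step 1
Reactants: 1 4-methoxy-2-methylaniline
Product: 2 2-iodo-4-methoxy-6-methylaniline
Conditions: I2 (1.05 equiv), NaHCO3, CH2Cl2/H2O, 0 °C → rt
Reagents that add atoms: iodine, II
Why: Electrophilic aromatic iodination directed by NH2, the strongest donor, whose para position is blocked by OMe and one ortho position by CH3, so iodine should enter the free ortho position.

Step 2
Reactants: 2 2-iodo-4-methoxy-6-methylaniline
Product: 4 2-bromo-1-iodo-5-methoxy-3-methylbenzene, via arenediazonium bromide 3 (not isolated)
Conditions: NaNO2, 48% aq HBr, MeCN, 0 °C; then CuBr (0.3 equiv), 60 °C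
Reagents that add atoms: sodium nitrite, [Na+].[O-]N=O (nitrogen of intermediate 3 only); hydrobromic acid, Br
Why: Sandmeyer bromination replaces NH2 by Br without touching the C–I bond, which places the more reactive iodide at the less hindered position and the bromide between CH3 and the iodide.

Step 3
Reactants: 5 (R)-linalool; 4 2-bromo-1-iodo-5-methoxy-3-methylbenzene
Product: 7 (3R)-1-(2-bromo-5-methoxy-3-methylphenyl)-3,7-dimethyloct-6-en-3-ol, via alkylborane 6 (not isolated)
Conditions: 9-BBN (1.5 equiv), THF, 0 °C → rt; then 4, PdCl2(dppf) (3 mol %), 3 M aq K3PO4, DMF, 50 °C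
Reagents that add atoms: 9-borabicyclo[3.3.1]nonane, B1C2CCCC1CCC2 (boron of intermediate 6 only)
Why: 9-BBN hydroborates only the monosubstituted vinyl group (anti-Markovnikov) and the B-alkyl Suzuki–Miyaura coupling then takes place at C–I, which undergoes oxidative addition far faster than the doubly ortho-substituted C–Br, while the carbinol stereocentre is not involved.

Step 4
Reactants: 7 (3R)-1-(2-bromo-5-methoxy-3-methylphenyl)-3,7-dimethyloct-6-en-3-ol
Product: 8 (2R)-6-methoxy-2,8-dimethyl-2-(4-methylpent-3-en-1-yl)chroman
Conditions: Pd(OAc)2 (3 mol %), 2-(di-tert-butylphosphino)-1,1′-binaphthyl (6 mol %), NaOtBu (1.5 equiv), toluene, 80 °C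
Reagents that add atoms: none
Why: Buchwald–Hartwig-type intramolecular C–O coupling closes the six-membered ring at the aryl carbon, the tertiary alkoxide having no hydrogen on the carbinol carbon for β-hydride elimination, and C2 keeps its configuration because its C–O bond is never broken.

Step 5
Reactants: 8 (2R)-6-methoxy-2,8-dimethyl-2-(4-methylpent-3-en-1-yl)chroman
Product: 10 3-[(2S)-6-methoxy-2,8-dimethylchroman-2-yl]propanoic acid, via chromanylpropanal 9 (not isolated)
Conditions: O3/O2, MeCN/H2O 9:1, 0 °C, to the alkene end point; N2 purge; then NaClO2, NaH2PO4, 0 °C → rt; aq NaHSO3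
Reagents that add atoms: ozone, [O-][O+]=O; sodium chlorite, [Na+].[O-]Cl=O; water, O
Why: Ozonolysis in wet acetonitrile cleaves the trisubstituted alkene (much faster than the arene) directly to aldehyde 9 and acetone, and Pinnick-type chlorite oxidation in the same flask should give the acid, the hydrogen peroxide formed in the first stage destroying hypochlorite before it can chlorinate the ring.

Step 6
Reactants: 10 3-[(2S)-6-methoxy-2,8-dimethylchroman-2-yl]propanoic acid
Product: 11 1,3-dioxoisoindolin-2-yl 3-[(2S)-6-methoxy-2,8-dimethylchroman-2-yl]propanoate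
Conditions: N-hydroxyphthalimide (1.1 equiv), DIC (1.1 equiv), DMAP (10 mol %), CH2Cl2, rt
Reagents that add atoms: N-hydroxyphthalimide, O=C1c2ccccc2C(=O)N1O
Why: Steglich-type carbodiimide esterification should give the redox-active N-acyloxyphthalimide without touching the remote stereocentre.

Step 7
Reactants: 12 (R)-citronellyl bromide
Product: 13 (6S)-6,10-dimethylundec-9-en-1-yne
Conditions: propyne, n-BuLi (2 equiv), TMEDA, Et2O/hexane, −78 → 0 °C; then 12, DMPU, 0 °C → rt; aq NH4Cl
Reagents that add atoms: 1,3-dilithiopropyne, [Li]CC#C[Li] (made in the flask from propyne, CC#C, and n-BuLi)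
Why: SN2 alkylation of the propargylic carbon of 1,3-dilithiopropyne by the primary bromide should give the terminal alkyne after protonation, the stereocentre being two carbons from the reacting centre (the descriptor changes from R to S only through CIP priorities).

Step 8
Reactants: 13 (6S)-6,10-dimethylundec-9-en-1-yne
Product: 16 (2E,7S)-3,7,11-trimethyldodeca-2,10-dien-1-ol, via alkenylalane 14 (not isolated), via lithium aluminate 15 (not isolated)
Conditions: Me3Al (2 equiv), Cp2ZrCl2 (20 mol %), CH2Cl2, 0 °C → rt; volatiles removed; n-BuLi, THF, −78 °C; (CH2O)n, → rt; aqueous work-up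
Reagents that add atoms: trimethylaluminium, C[Al](C)C; n-butyllithium, [Li]CCCC (butyl on aluminium in intermediate 15 only); formaldehyde (from paraformaldehyde), C=O
Why: Negishi zirconium-catalysed methylalumination adds CH3 and Al syn across the terminal alkyne with Al on the terminal carbon, and the derived aluminate adds to formaldehyde with retention of alkene geometry, so the E allylic alcohol should result while the trisubstituted alkene stays inert.

Step 9
Reactants: 16 (2E,7S)-3,7,11-trimethyldodeca-2,10-dien-1-ol
Product: 17 (3R,7S)-3,7,11-trimethyldodec-10-en-1-ol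
Conditions: Ru(OAc)2[(S)-BINAP] (0.5 mol %), H2 (100 atm), MeOH/H2O 95:5, 20 °C
Reagents that add atoms: none
Why: Noyori hydroxyl-directed asymmetric hydrogenation, in which the (S)-BINAP catalyst with an E-configured 3-methylalk-2-en-1-ol should deliver hydrogen to the face that gives the 3R centre (geraniol → (R)-citronellol sense, catalyst control), while the isolated C10=C11 alkene, which has no coordinating group, is not reduced.

Step 10
Reactants: 17 (3R,7S)-3,7,11-trimethyldodec-10-en-1-ol
Product: 19 (3R,7S)-3,7,11-trimethyldodec-10-enoic acid, via aldehyde 18 (not isolated)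
Conditions: TEMPO (20 mol %), PhI(OAc)2 (2.2 equiv), MeCN/H2O 1:1, rt
Reagents that add atoms: water, O
Why: Oxoammonium (TEMPO/PhI(OAc)2) oxidation takes the primary alcohol through aldehyde 18 and its hydrate to the acid, and neither the β-stereocentre (not enolisable at the stereogenic carbon) nor the alkene should be affected.

Step 11
Reactants: 19 (3R,7S)-3,7,11-trimethyldodec-10-enoic acid
Product: 20 1,3-dioxoisoindolin-2-yl (3R,7S)-3,7,11-trimethyldodec-10-enoate
Conditions: N-hydroxyphthalimide (1.1 equiv), DIC (1.1 equiv), DMAP (10 mol %), CH2Cl2, rt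
Reagents that add atoms: N-hydroxyphthalimide, O=C1c2ccccc2C(=O)N1O
Why: Steglich-type carbodiimide esterification, as in step 6, should give the second redox-active ester.

Step 12
Reactants: 11 1,3-dioxoisoindolin-2-yl 3-[(2S)-6-methoxy-2,8-dimethylchroman-2-yl]propanoate (1 equiv); 20 1,3-dioxoisoindolin-2-yl (3R,7S)-3,7,11-trimethyldodec-10-enoate (2.5 equiv)
Product: 21 (2R)-6-methoxy-2,8-dimethyl-2-[(4R,8S)-4,8,12-trimethyltridec-11-en-1-yl]chroman
Conditions: NiCl2·6H2O (20 mol %), 4,4′,4″-tri-tert-butyl-2,2′:6′,2″-terpyridine (20 mol %), AgNO3 (0.3 equiv), NMP, undivided cell, Mg anode/RVC cathode, constant current, rt; dilute aq HCl work-up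
Reagents that add atoms: none
Why: Cathodically reduced terpyridine–nickel transfers an electron to each N-acyloxyphthalimide, which loses CO2 and phthalimide anion to give the primary radicals at C2′ (from 11) and C3′ (from 20); successive capture of both radicals at nickel and reductive elimination from the dialkylnickel forms the C2′–C3′ bond, while magnesium is oxidised at the anode. The closest known reaction type is the nickel-electrocatalytic doubly decarboxylative C(sp3)–C(sp3) coupling of two redox-active esters, a reductive counterpart of mixed Kolbe electrolysis that is established for primary–primary pairs. No ring is closed and no stereocentre is created; C2, C4′ and C8′ are not radical carbons (C4′ is next to the C3′ radical, C2 is two bonds from the C2′ radical), so all three should pass through unchanged. The selectivity needed is cross- over homo-coupling, which is statistical for two primary radicals and is biased by using the more accessible ester 20 in excess, so that 11 ends mainly in the cross product; the hydrocarbon homodimer of 20 is far less polar than the aryl ether 21 and should be separable. Because the radicals are made by reduction, the easily oxidised 6-methoxychroman ring and the C11′=C12′ alkene, which is too remote from C3′ for 5- or 6-membered cyclisation, should not take part.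

Step 13
Reactants: 21 (2R)-6-methoxy-2,8-dimethyl-2-[(4R,8S)-4,8,12-trimethyltridec-11-en-1-yl]chroman
Product: 22 (2R)-2,8-dimethyl-2-[(4R,8S)-4,8,12-trimethyltridec-11-en-1-yl]chroman-6-ol
Conditions: NaSEt (5 equiv), degassed DMF, 130 °C, argon; dilute aq HCl work-up
Reagents that add atoms: none
Why: Thiolate SN2 attack at the unhindered O–CH3 carbon should cleave the aryl methyl ether, whereas the tertiary C2–O1 ring ether cannot react by SN2 and the alkene and stereocentres are inert to these non-acidic conditions.

**Compound list**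

1 | 4-methoxy-2-methylaniline | Cc1cc(OC)ccc1N | starting material
2 | 2-iodo-4-methoxy-6-methylaniline | Cc1cc(OC)cc(I)c1N | intermediate
3 | 2-iodo-4-methoxy-6-methylbenzenediazonium bromide | Cc1cc(OC)cc(I)c1[N+]#N.[Br-] | intermediate
4 | 2-bromo-1-iodo-5-methoxy-3-methylbenzene | Cc1cc(OC)cc(I)c1Br | intermediate
5 | (R)-linalool, (3R)-3,7-dimethylocta-1,6-dien-3-ol | CC(C)=CCC[C@](O)(C)C=C | starting material
6 | (3S)-1-(9-borabicyclo[3.3.1]nonan-9-yl)-3,7-dimethyloct-6-en-3-ol (geometry of 5 unchanged; descriptor changes by CIP priority only) | CC(C)=CCC[C@](O)(C)CCB1C2CCCC1CCC2 | intermediate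
7 | (3R)-1-(2-bromo-5-methoxy-3-methylphenyl)-3,7-dimethyloct-6-en-3-ol | CC(C)=CCC[C@](O)(C)CCc1cc(OC)cc(C)c1Br | intermediate
8 | (2R)-6-methoxy-2,8-dimethyl-2-(4-methylpent-3-en-1-yl)chroman | CC(C)=CCC[C@]1(C)CCc2cc(OC)cc(C)c2O1 | intermediate
9 | 3-[(2S)-6-methoxy-2,8-dimethylchroman-2-yl]propanal | O=CCC[C@]1(C)CCc2cc(OC)cc(C)c2O1 | intermediate
10 | 3-[(2S)-6-methoxy-2,8-dimethylchroman-2-yl]propanoic acid | OC(=O)CC[C@]1(C)CCc2cc(OC)cc(C)c2O1 | intermediate
11 | 1,3-dioxoisoindolin-2-yl 3-[(2S)-6-methoxy-2,8-dimethylchroman-2-yl]propanoate | O=C(CC[C@]1(C)CCc2cc(OC)cc(C)c2O1)ON1C(=O)c2ccccc2C1=O | intermediate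
12 | (R)-citronellyl bromide, (6R)-8-bromo-2,6-dimethyloct-2-ene | CC(C)=CCC[C@@H](C)CCBr | starting material
13 | (6S)-6,10-dimethylundec-9-en-1-yne | CC(C)=CCC[C@@H](C)CCCC#C | intermediate
14 | dimethyl[(1E,6S)-2,6,10-trimethylundeca-1,9-dien-1-yl]alumane | CC(C)=CCC[C@@H](C)CCC/C(C)=C/[Al](C)C | intermediate
15 | lithium butyl(dimethyl)[(1E,6S)-2,6,10-trimethylundeca-1,9-dien-1-yl]aluminate | CC(C)=CCC[C@@H](C)CCC/C(C)=C/[Al-](C)(C)CCCC.[Li+] | intermediate
16 | (2E,7S)-3,7,11-trimethyldodeca-2,10-dien-1-ol | CC(C)=CCC[C@@H](C)CCC/C(C)=C/CO | intermediate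
17 | (3R,7S)-3,7,11-trimethyldodec-10-en-1-ol | CC(C)=CCC[C@@H](C)CCC[C@@H](C)CCO | intermediate
18 | (3R,7S)-3,7,11-trimethyldodec-10-enal | CC(C)=CCC[C@@H](C)CCC[C@@H](C)CC=O | intermediate
19 | (3R,7S)-3,7,11-trimethyldodec-10-enoic acid | CC(C)=CCC[C@@H](C)CCC[C@@H](C)CC(=O)O | intermediate
20 | 1,3-dioxoisoindolin-2-yl (3R,7S)-3,7,11-trimethyldodec-10-enoate | CC(C)=CCC[C@@H](C)CCC[C@@H](C)CC(=O)ON1C(=O)c2ccccc2C1=O | intermediate
21 | (2R)-6-methoxy-2,8-dimethyl-2-[(4R,8S)-4,8,12-trimethyltridec-11-en-1-yl]chroman | CC(C)=CCC[C@@H](C)CCC[C@@H](C)CCC[C@]1(C)CCc2cc(OC)cc(C)c2O1 | intermediate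
22 | (2R)-2,8-dimethyl-2-[(4R,8S)-4,8,12-trimethyltridec-11-en-1-yl]chroman-6-ol | CC(C)=CCC[C@@H](C)CCC[C@@H](C)CCC[C@]1(C)CCc2cc(O)cc(C)c2O1 | target

**Step count**

Total: 13 steps. Longest linear sequence: 8 steps (steps 1–6, 12, 13); the side-chain branch is 5 steps (7–11) before the union.

**Steps most likely to fail, with fallbacks**

Step 12. The process at risk is the statistical pairing of two equally reactive primary radicals at nickel, which gives homodimers of either partner, together with cathodic over-reduction of the esters to the decarboxylated alkanes. The fallback replaces the radical–radical union by a polarity-differentiated decarboxylative Negishi alkyl–alkyl coupling; it sets out from 20 and 11 and comes back at 21. Ester 20 is converted by photochemical iododecarboxylation (LiI, cat. PPh3, 456 nm, acetone) into (2R,6S)-1-iodo-2,6,10-trimethylundec-9-ene F1. Iodine–zinc exchange (Et2Zn, cat. CuI, 50 °C, volatiles then removed) should give bis[(2R,6S)-2,6,10-trimethylundec-9-en-1-yl]zinc F2. F2 (2 equiv) and ester 11 with NiCl2·glyme and 4,4′-di-tert-butyl-2,2′-bipyridine in THF/DMF at rt should then give 21, only the chroman partner passing through a radical.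

Step 4. The process at risk is slow oxidative addition of Pd(0) into the doubly ortho-substituted, electron-rich C–Br bond, so that hydrodebromination or catalyst decay outruns C–O reductive elimination. The fallback moves the ring closure to copper and an aryl iodide (Ullmann-type etherification through a copper(I) alkoxide); it sets out from 7 and comes back at 8. Aromatic Finkelstein exchange (NaI, cat. CuI, trans-N,N′-dimethylcyclohexane-1,2-diamine, dioxane, 110 °C) should give (3R)-1-(2-iodo-5-methoxy-3-methylphenyl)-3,7-dimethyloct-6-en-3-ol F3. Closure of F3 with CuI, 3,4,7,8-tetramethyl-1,10-phenanthroline and Cs2CO3 in toluene at 110 °C should give 8, again without breaking the carbinol C–O bond.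

Step 13. The process at risk is incomplete SN2 demethylation of the electron-rich ether at a temperature the product tolerates, and air oxidation of the phenoxide formed in the hot basic medium. The fallback changes the protecting-group strategy before the alkene is present; it sets out from 10 and comes back at 22. Acid 10 is demethylated with BBr3 (CH2Cl2, −78 → 0 °C) to 3-[(2S)-6-hydroxy-2,8-dimethylchroman-2-yl]propanoic acid F4. Acetylation of the phenoxide (Ac2O, aq NaOH, 0 °C) gives 3-[(2S)-6-acetoxy-2,8-dimethylchroman-2-yl]propanoic acid F5. Esterification as in step 6 gives 1,3-dioxoisoindolin-2-yl 3-[(2S)-6-acetoxy-2,8-dimethylchroman-2-yl]propanoate F6. Electrolysis of F6 with 20 under the conditions of step 12 should give (2R)-2,8-dimethyl-2-[(4R,8S)-4,8,12-trimethyltridec-11-en-1-yl]chroman-6-yl acetate F7. Methanolysis of F7 (K2CO3, MeOH, rt, argon) should give 22.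

**Further compounds**

F1 | step 12 | (2R,6S)-1-iodo-2,6,10-trimethylundec-9-ene | CC(C)=CCC[C@@H](C)CCC[C@@H](C)CI
F2 | step 12 | bis[(2R,6S)-2,6,10-trimethylundec-9-en-1-yl]zinc | CC(C)=CCC[C@@H](C)CCC[C@@H](C)C[Zn]C[C@H](C)CCC[C@H](C)CCC=C(C)C
F3 | step 4 | (3R)-1-(2-iodo-5-methoxy-3-methylphenyl)-3,7-dimethyloct-6-en-3-ol | CC(C)=CCC[C@](O)(C)CCc1cc(OC)cc(C)c1I
F4 | step 13 | 3-[(2S)-6-hydroxy-2,8-dimethylchroman-2-yl]propanoic acid | OC(=O)CC[C@]1(C)CCc2cc(O)cc(C)c2O1
F5 | step 13 | 3-[(2S)-6-acetoxy-2,8-dimethylchroman-2-yl]propanoic acid | OC(=O)CC[C@]1(C)CCc2cc(OC(C)=O)cc(C)c2O1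
F6 | step 13 | 1,3-dioxoisoindolin-2-yl 3-[(2S)-6-acetoxy-2,8-dimethylchroman-2-yl]propanoate | O=C(CC[C@]1(C)CCc2cc(OC(C)=O)cc(C)c2O1)ON1C(=O)c2ccccc2C1=O
F7 | step 13 | (2R)-2,8-dimethyl-2-[(4R,8S)-4,8,12-trimethyltridec-11-en-1-yl]chroman-6-yl acetate | CC(C)=CCC[C@@H](C)CCC[C@@H](C)CCC[C@]1(C)CCc2cc(OC(C)=O)cc(C)c2O1
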